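Molar concentration is the unit to watch. The step to target and by-product uses substrate at a rate that goes with its concentration, and self-condensation with the square of it. So I name s, the substrate concentration at which the two paths use substrate equally fast.

| setting | north | south-west | flask |
|---|---|---|---|
| substrate | 0.013 M | 0.030 M | 0.020 M |
| remark | run made earlier | run made earlier |  |
| time |  |  | 5.0 d |

- north (time / d: target / %): 0.0417: 64.5; 0.0833: 69.4; 0.167: 70.4; 0.417: 69.3; 0.833: 68.4; 1.67: 67.7; 4.00: 64.4
- south-west (time / d: target / %): 0.0417: 49.9; 0.0833: 51.5; 0.167: 51.9; 0.417: 49.9; 0.833: 48.3; 1.67: 45.4; 4.00: 39.8

(standard deviation of a reading: 0.3 percentage points)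

* the best time, 5.0 d at the latest, for target
* the amount of target, in percent of the substrate charged, at that time

- percentages count the substrate that a species holds: one self-condensation product counts as two
- the numbers in the tables scatter with a standard deviation of 0.3 percentage points
- reactions considered so far: substrate <-> target + by-product; 2 substrate -> self-condensation product

Setting the way back aside, I divide one rate by the other and integrate. The target's share is then ln(1 + r)/r, where r is the charge divided by s. The south-west peak reading is 51.9%. I try r = 2.3 and solve the formula for r from the logarithm: this returns 2.30. Going round once more returns 2.30, so I put s at 0.0130 M: an estimate from one run with the way back set aside, not a measurement of the crossover concentration. For the flask this gives 60.6%.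

The weak link is that s comes from one run. For the north run it gives 69.4%, but the reading is 70.4%, a miss of 1 percentage point, larger than the scatter of 0.3 points. I scale that miss linearly with charge between the two runs and commit to 61.2%, at about 0.167 d, where both runs read highest.

The forecast, reckoned another way, says 61.2% at 0.16 d: “Both runs peak near 0.17 d (between about 0.1 and 0.3 d), so the flask should too”.

The flask gives 61.0% at 0.111 d, and still 60.9% at 0.167 d.

    substrate ⇌ target + by-product (K = 0.320 M, k = 0.0370 min⁻¹)
    2 substrate → self-condensation product (k = 1.20 M⁻¹ min⁻¹)

With self-condensation taken away, the flask's highest target goes from 61.0% to 94.4%, the larger of the two simulated effects. At the start of this flask, the forward step to target uses substrate at 0.77 times the rate of self-condensation, so substrate starts above the concentration at which the two paths use it equally fast. The neighbour charged with 0.080 M has r = 6.14 on my estimate of s, for which the formula gives 32.0%; that flask reaches 31.4%.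

The numbers in the tables stem from a simulated flask for an exercise, and the scatter is random.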